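Its constants are invented; the flask was simulated.

With 0.05 mol% of catalyst, each free catalyst faces 2000 substrate, so the outcome of a short run is a count of rounds.

in all of them: substrate 0.80 M; coupling partner 1.20 equiv; free catalyst 0.05 mol%; time 5.0 min
- Friday's: temperature 70 °C
- Thursday's: temperature 40 °C

- the best flask by amount of product, in percent of the substrate charged; "all alike" if 1.5 percentage points covers them all (Friday's / Thursday's / all alike)
- amount of product at the end, in percent of the substrate charged, Friday's
- amount of product at the end, in percent of the substrate charged, Thursday's

- for a step with 2 of a species take k times the square, and two of it per event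
- the constants hold at 70 °C; other temperatures follow from the activation energies and enthalpies

    catalyst intermediate C → released group + catalyst intermediate D (k1 = 7.3 s⁻¹, Ea1 = 70.0 kJ mol⁻¹)
    catalyst intermediate D → free catalyst + product (k2 = 8.0 s⁻¹, Ea2 = 69.0 kJ mol⁻¹)
    catalyst intermediate A ⇌ catalyst intermediate B (K3 = 1.7, k3 = 8.4 s⁻¹, Ea3 = 69.0 kJ mol⁻¹, ΔH3 = −62.0 kJ mol⁻¹)
    2 free catalyst → spent catalyst (k4 = 1.0 M⁻¹ s⁻¹, Ea4 = 52.0 kJ mol⁻¹)
    substrate + free catalyst ⇌ catalyst intermediate A (K5 = 2.7 M⁻¹, k5 = 3.0 M⁻¹ s⁻¹, Ea5 = 61.0 kJ mol⁻¹, ΔH5 = −16.0 kJ mol⁻¹)
    coupling partner + catalyst intermediate B → catalyst intermediate C (k6 = 8.7 M⁻¹ s⁻¹, Ea6 = 48.0 kJ mol⁻¹)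
    (constants at 70 °C)

The catalyst pool is 0.400 mM, far below the reagents. After a short start every step of the round therefore carries the same flow, and each form holds catalyst in proportion to its wait per round. The waits are reckoned backwards from the exit, for Friday's flask at its charge.

Catalyst intermediate D: one over its rate constant, 0.125 s.
Catalyst intermediate C: likewise, 0.137 s.
Catalyst intermediate B: one over its rate constant times [coupling partner], 0.120 s.
Catalyst intermediate A: one over its forward constant, plus the wait on B over the equilibrium constant, a term that counts the falling back of B, 0.189 s.
Free catalyst: one over the forward constant plus the wait on A over the equilibrium constant, all over [substrate], 0.504 s.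

These add up to 1.08 s. This sum is the round time: the mean time one catalyst needs for one full round at the reagent levels of the moment. Product, in percent of substrate, is then time over round time, times loading.

In this reckoning time and loading enter as plain multipliers, and together they give a first answer of 13.9% for Friday's flask.

More loading also feeds the loss to spent catalyst. Free catalyst holds 46.9% of the pool, which makes it the resting state. Its half-life by that loss is 44.4 min, longer than the run, so the reckoning sets the loss aside.

Substrate acts with a reckoned order of 0.469, and coupling partner with 0.207. No single rate-limiting step stands out, since the other waits together exceed the longest.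

Those orders call for a second round. The mean reagent levels lie below the charge by half of the first answer:

[substrate] = 0.744 M, [coupling partner] = 0.904 M
round time = 1.13 s
Friday's product = 13.3%

Temperature is the last setting. Cooling to 40 °C slows the coupling step by a factor of 5.0 and the binding of substrate by 7.8, while both equilibrium constants grow. The same waits for Thursday's flask, in the same order, are:

1.27 s, 1.44 s, 0.600 s, 1.25 s, 3.57 s
round time = 8.13 s
Thursday's product = 1.85%

The flask to pick is Friday's.

The forecast gives Friday's, with 12.9% and 1.8%, holding that “the product is set by turnover frequency times time”.

Friday's flask gives 13.0% and Thursday's 1.81%, so the best is Friday's. At 5.00 min, free catalyst in Friday's flask stands at 46.9% of the catalyst charged. The round time applies once more to the same flask as Thursday's at 65 °C, where the same waits at the charge, in the same order, are: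

0.179 s, 0.197 s, 0.154 s, 0.236 s, 0.672 s
round time = 1.44 s
first answer = 10.4%

That flask holds 9.89% of product at 5.00 min.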